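**Retrosynthetic overview**

- Feature: in the lactone ring, C1(=O) sits on C8a and C4 on C4a of ring A, with O2 and the pentyl-bearing C3 between them. These are the atoms joined when an o-quinoid ketene methide (C4=C4a–C8a=C1=O) adds across the C=O of hexanal.
- Disconnections: the three O–Me bonds (final BBr3); the C3=C4 double bond (E1cB opening and oxidative re-lactonisation of the racemic dihydroisocoumarin); C3–C4 and C1–O2 (benzocyclobutenone/hexanal [4+2]); the four-membered ring (aryne/ketene acetal [2+2]); the diaryl ether C–O bond (SNAr).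
- Ring order: rings A and B are bought as arenes; the cyclobutenone ring is formed in step 6; the lactone ring is closed in step 7, opened in step 8 and closed again at the isocoumarin level in step 9.
- All three phenols are carried as methyl ethers so that no OH group quenches the ketene.

Key step: step 7

Remark: compound 17 is made as a racemate; its only stereocentre (C3) is removed in step 8 and the target is achiral.

**Route**

Step 1
Reactants: 1 olivetol dimethyl ether (1,3-dimethoxy-5-pentylbenzene)
Product: 3 2,4-dimethoxy-6-pentylbenzaldehyde, via aryl iminium chloride 2 (not isolated)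
Conditions: POCl3, DMF, 0 → 80 °C; then ice-water
Reagents that add atoms: N,N-dimethylformamide, CN(C)C=O; water, O
Why: Vilsmeier–Haack formylation should take place at the ring position para to one methoxy group and ortho to the other (next to the pentyl chain), which is favoured over the position flanked by both methoxy groups, and the iminium salt 2 is hydrolysed on work-up.

Step 2
Reactants: 3 2,4-dimethoxy-6-pentylbenzaldehyde
Product: 5 2,4-dimethoxy-6-pentylphenol, via aryl formate 4 (not isolated)
Conditions: mCPBA, CH2Cl2, 0 °C → rt; then K2CO3 (cat.), MeOH, rt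
Reagents that add atoms: mCPBA (3-chloroperoxybenzoic acid), O=C(OO)c1cccc(Cl)c1
Why: In this Dakin-type Baeyer–Villiger oxidation the electron-rich aryl group migrates in preference to hydrogen, and the formate 4 is cleaved by methanolysis.

Step 3
Reactants: 5 2,4-dimethoxy-6-pentylphenol; 6 2-fluoro-4-methoxy-1-nitrobenzene
Product: 7 1,5-dimethoxy-2-(5-methoxy-2-nitrophenoxy)-3-pentylbenzene
Conditions: K2CO3, DMF, 80 °C
Reagents that add atoms: none
Why: SNAr through a Meisenheimer complex; fluoride ortho to the nitro group is displaced readily even by a phenoxide with two ortho substituents, whereas the methoxy group para to the nitro group is a far poorer leaving group.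

Step 4
Reactants: 7 1,5-dimethoxy-2-(5-methoxy-2-nitrophenoxy)-3-pentylbenzene
Product: 8 2-(2,4-dimethoxy-6-pentylphenoxy)-4-methoxyaniline
Conditions: H2 (1 atm), Pd/C, EtOAc–EtOH, rt
Reagents that add atoms: none
Why: Catalytic hydrogenation reduces the nitroarene to the aniline and leaves the aryl ethers untouched.

Step 5
Reactants: 8 2-(2,4-dimethoxy-6-pentylphenoxy)-4-methoxyaniline
Product: 10 2-(2-bromo-5-methoxyphenoxy)-1,5-dimethoxy-3-pentylbenzene, via arenediazonium bromide 9 (not isolated)
Conditions: NaNO2 (1.05 equiv), 48% aq HBr, MeCN, 0 °C; then CuBr (20 mol %), 0 → 60 °C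
Reagents that add atoms: hydrogen bromide, Br
Why: Sandmeyer bromination puts the halogen on the carbon that will carry the lactone carbonyl, without electrophilic bromination of the electron-rich ring B; Pschorr closure to a dibenzofuran is blocked because both ortho positions of ring B are substituted.

Step 6
Reactants: 10 2-(2-bromo-5-methoxyphenoxy)-1,5-dimethoxy-3-pentylbenzene; 11 1,1-diethoxyethene
Product: 14 5-(2,4-dimethoxy-6-pentylphenoxy)-3-methoxybicyclo[4.2.0]octa-1,3,5-trien-7-one, via 3-aryloxy-5-methoxybenzyne 12 (not isolated), via diethyl acetal 13 (not isolated)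
Conditions: NaNH2 (3 equiv), 11 (3 equiv), THF, 65 °C; then 1 M aq HCl, THF, rt
Reagents that add atoms: water, O
Why: Dehydrobromination can only use the single hydrogen ortho to bromine and gives aryne 12; in the aryne/ketene acetal [2+2] the nucleophilic CH2 terminus should add to the aryne carbon remote from the aryloxy group, so the acetal carbon ends up next to the aryloxy-bearing carbon, and mild acid hydrolysis then frees the ketone.

Step 7
Reactants: 14 5-(2,4-dimethoxy-6-pentylphenoxy)-3-methoxybicyclo[4.2.0]octa-1,3,5-trien-7-one; 15 hexanal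
Product: 17 racemic 8-(2,4-dimethoxy-6-pentylphenoxy)-6-methoxy-3-pentylisochroman-1-one, via o-quinoid ketene methide 16 (not isolated)
Conditions: PhCl, 150 °C, sealed tube, 14 added slowly to 15 (10 equiv)
Reagents that add atoms: none
Why: Heat should break the C7–C8 bond of the four-membered ring in a conrotatory 4π electrocyclic opening, giving the ketene methide 16 with an exocyclic CH2 on C4a and a ketene on C8a. Compound 16 then acts as the heterodiene C4=C4a–C8a=C1 towards the C=O of hexanal in a hetero-Diels–Alder reaction that forms C3–C4 and C1–O2 and restores the aromatic sextet of ring A. The closest known reaction type is the thermal capture of benzocyclobutenone-derived ketene methides by carbonyl and alkene 2π partners; an enolisable aliphatic aldehyde is the less explored partner. The lactone ring closes by an intermolecular [4+2] cycloaddition that makes two bonds of the six-membered ring at once. C3 is formed without control as a racemate, which does not matter because this centre becomes sp2 in step 8. The orientation is set by polarity (aldehyde oxygen to the electrophilic ketene carbon, aldehyde carbon to the methylene terminus); capture has to outrun ketene dimerisation, which is addressed by slow addition into excess hexanal and by the absence of free OH groups.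

Step 8
Reactants: 17 racemic 8-(2,4-dimethoxy-6-pentylphenoxy)-6-methoxy-3-pentylisochroman-1-one
Product: 18 (E)-2-(2,4-dimethoxy-6-pentylphenoxy)-6-(hept-1-en-1-yl)-4-methoxybenzoic acid
Conditions: LiN(iPr)2 (1.3 equiv), THF, −78 → 0 °C; then 1 M aq HCl
Reagents that add atoms: none
Why: Only the C4 hydrogens are acidified by the ortho lactone carbonyl, so lateral deprotonation and E1cB loss of the carboxylate should open the ring to the conjugated alkenyl acid; this avoids radical or electrophilic bromination, which could not distinguish C4 from the benzylic CH2 of the ring B pentyl chain or spare the electron-rich ring B.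

Step 9
Reactants: 18 (E)-2-(2,4-dimethoxy-6-pentylphenoxy)-6-(hept-1-en-1-yl)-4-methoxybenzoic acid
Product: 19 8-(2,4-dimethoxy-6-pentylphenoxy)-6-methoxy-3-pentyl-1H-isochromen-1-one
Conditions: Pd(OAc)2 (10 mol %), NaOAc, O2 (1 atm), DMSO, 80 °C
Reagents that add atoms: none
Why: Wacker-type oxidative lactonisation with divalent palladium: 6-endo oxypalladation puts the carboxylate oxygen on C3 and palladium on the benzylic C4, β-hydride elimination of the C3 hydrogen gives the C3=C4 bond, and O2 reoxidises zerovalent palladium.

Step 10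
Reactants: 19 8-(2,4-dimethoxy-6-pentylphenoxy)-6-methoxy-3-pentyl-1H-isochromen-1-one
Product: 20 8-(2,4-dihydroxy-6-pentylphenoxy)-6-hydroxy-3-pentyl-1H-isochromen-1-one (CNP0213708.0)
Conditions: BBr3 (6 equiv), CH2Cl2, −78 °C → rt; then H2O
Reagents that add atoms: none
Why: BBr3 cleaves the three aryl methyl ethers by Lewis acid complexation and bromide attack on methyl, while the diaryl ether and the isocoumarin lactone should survive.

**Compound list**

1 | olivetol dimethyl ether (1,3-dimethoxy-5-pentylbenzene) | CCCCCc1cc(OC)cc(OC)c1 | starting material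
2 | [(2,4-dimethoxy-6-pentylphenyl)methylidene]dimethylammonium chloride | CCCCCc1cc(OC)cc(OC)c1C=[N+](C)C.[Cl-] | intermediate
3 | 2,4-dimethoxy-6-pentylbenzaldehyde | CCCCCc1cc(OC)cc(OC)c1C=O | intermediate
4 | 2,4-dimethoxy-6-pentylphenyl formate | CCCCCc1cc(OC)cc(OC)c1OC=O | intermediate
5 | 2,4-dimethoxy-6-pentylphenol | CCCCCc1cc(OC)cc(OC)c1O | intermediate
6 | 2-fluoro-4-methoxy-1-nitrobenzene | COc1ccc([N+](=O)[O-])c(F)c1 | starting material
7 | 1,5-dimethoxy-2-(5-methoxy-2-nitrophenoxy)-3-pentylbenzene | CCCCCc1cc(OC)cc(OC)c1Oc1cc(OC)ccc1[N+](=O)[O-] | intermediate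
8 | 2-(2,4-dimethoxy-6-pentylphenoxy)-4-methoxyaniline | CCCCCc1cc(OC)cc(OC)c1Oc1cc(OC)ccc1N | intermediate
9 | 2-(2,4-dimethoxy-6-pentylphenoxy)-4-methoxybenzenediazonium bromide | CCCCCc1cc(OC)cc(OC)c1Oc1cc(OC)ccc1[N+]#N.[Br-] | intermediate
10 | 2-(2-bromo-5-methoxyphenoxy)-1,5-dimethoxy-3-pentylbenzene | CCCCCc1cc(OC)cc(OC)c1Oc1cc(OC)ccc1Br | intermediate
11 | 1,1-diethoxyethene | CCOC(=C)OCC | starting material
12 | 3-(2,4-dimethoxy-6-pentylphenoxy)-5-methoxybenzyne | CCCCCc1cc(OC)cc(OC)c1OC1=CC(OC)=CC#C1 | intermediate
13 | 7,7-diethoxy-5-(2,4-dimethoxy-6-pentylphenoxy)-3-methoxybicyclo[4.2.0]octa-1,3,5-triene | CCOC1(OCC)Cc2cc(OC)cc(Oc3c(OC)cc(OC)cc3CCCCC)c21 | intermediate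
14 | 5-(2,4-dimethoxy-6-pentylphenoxy)-3-methoxybicyclo[4.2.0]octa-1,3,5-trien-7-one | COc1cc2CC(=O)c2c(Oc2c(OC)cc(OC)cc2CCCCC)c1 | intermediate
15 | hexanal | CCCCCC=O | starting material
16 | o-quinoid ketene methide: [2-(2,4-dimethoxy-6-pentylphenoxy)-4-methoxy-6-methylidenecyclohexa-2,4-dien-1-ylidene]ketene | C=C1C=C(OC)C=C(Oc2c(OC)cc(OC)cc2CCCCC)C1=C=O | intermediate
17 | racemic 8-(2,4-dimethoxy-6-pentylphenoxy)-6-methoxy-3-pentylisochroman-1-one | CCCCCC1Cc2cc(OC)cc(Oc3c(OC)cc(OC)cc3CCCCC)c2C(=O)O1 | intermediate
18 | (E)-2-(2,4-dimethoxy-6-pentylphenoxy)-6-(hept-1-en-1-yl)-4-methoxybenzoic acid | CCCCC/C=C/c1cc(OC)cc(Oc2c(OC)cc(OC)cc2CCCCC)c1C(=O)O | intermediate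
19 | 8-(2,4-dimethoxy-6-pentylphenoxy)-6-methoxy-3-pentyl-1H-isochromen-1-one | CCCCCc1cc2cc(OC)cc(Oc3c(OC)cc(OC)cc3CCCCC)c2c(=O)o1 | intermediate
20 | 8-(2,4-dihydroxy-6-pentylphenoxy)-6-hydroxy-3-pentyl-1H-isochromen-1-one (CNP0213708.0) | CCCCCc1cc2cc(O)cc(Oc3c(O)cc(O)cc3CCCCC)c2c(=O)o1 | target

**Step count and risks**

Total step count: 10. Longest linear sequence: 10 steps (from compound 1).

Steps most likely to fail:

1. Step 7 (key step). The ketene methide may dimerise, or hexanal may undergo aldol self-condensation at 150 °C, faster than the weakly dienophilic aliphatic C=O is captured. Fallback, from 14 back to 17: 14 would be heated in methanol (sealed tube, 150 °C), where the alcohol traps the ketene methide efficiently to give the toluate methyl 2-(2,4-dimethoxy-6-pentylphenoxy)-4-methoxy-6-methylbenzoate F1. Lateral lithiation of F1 with LiN(iPr)2 in THF at −78 °C and addition of hexanal 15 should give an alkoxide that closes onto the ester on warming, delivering 17 by an ionic aldol/lactonisation sequence in place of the cycloaddition.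

2. Step 6. Amide may add to the aryne faster than the [2+2] with the ketene acetal, giving aminated by-products, or regiocontrol may be incomplete. Fallback, from 10 back to 14: 10 would be treated with lithium 2,2,6,6-tetramethylpiperidide in THF containing the lithium enolate of acetaldehyde (made in the flask from nBuLi and THF). The enolate carbon should add to the remote aryne carbon and the aryl anion should close onto the aldehyde carbon, giving the benzocyclobutenol racemic 5-(2,4-dimethoxy-6-pentylphenoxy)-3-methoxybicyclo[4.2.0]octa-1,3,5-trien-7-ol F2. Oxidation of F2 with Dess–Martin periodinane in CH2Cl2 would give 14.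

3. Step 9. Oxypalladation may proceed in the 5-exo sense, leading to phthalide-type closure, or the acid may re-add across the alkene without oxidation. Fallback, from 17 back to 19 (bypassing steps 8 and 9): the lactone 17 would be opened with Me2AlNMe2 (from AlMe3 and dimethylamine hydrochloride) in toluene to the hydroxy amide racemic 2-(2,4-dimethoxy-6-pentylphenoxy)-6-(2-hydroxyheptyl)-4-methoxy-N,N-dimethylbenzamide F3. Oxidation of F3 with Dess–Martin periodinane would give the keto amide 2-(2,4-dimethoxy-6-pentylphenoxy)-4-methoxy-N,N-dimethyl-6-(2-oxoheptyl)benzamide F4. Heating F4 with TsOH in toluene should close the enol oxygen onto the amide carbonyl with loss of dimethylamine and give 19.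

**Further compounds**

F1 | step 7 | methyl 2-(2,4-dimethoxy-6-pentylphenoxy)-4-methoxy-6-methylbenzoate | COC(=O)c1c(C)cc(OC)cc1Oc1c(OC)cc(OC)cc1CCCCC
F2 | step 6 | racemic 5-(2,4-dimethoxy-6-pentylphenoxy)-3-methoxybicyclo[4.2.0]octa-1,3,5-trien-7-ol | COc1cc2CC(O)c2c(Oc2c(OC)cc(OC)cc2CCCCC)c1
F3 | step 9 | racemic 2-(2,4-dimethoxy-6-pentylphenoxy)-6-(2-hydroxyheptyl)-4-methoxy-N,N-dimethylbenzamide | CCCCCC(O)Cc1cc(OC)cc(Oc2c(OC)cc(OC)cc2CCCCC)c1C(=O)N(C)C
F4 | step 9 | 2-(2,4-dimethoxy-6-pentylphenoxy)-4-methoxy-N,N-dimethyl-6-(2-oxoheptyl)benzamide | CCCCCC(=O)Cc1cc(OC)cc(Oc2c(OC)cc(OC)cc2CCCCC)c1C(=O)N(C)C
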